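**Retrosynthetic overview**
- Alternaric acid is cut at the skipped diene: a ruthenium-catalysed alkene–alkyne coupling joins an allyl-substituted dihydroxy acid to an alkynyl 3-acyl-dihydropyranone, with no protecting groups.
- The acylpyranone, the only ring, comes from a two-atom ring expansion (4 → 6) of (R)-β-butyrolactone by C-acylation/translactonisation with a β-keto ester; this is the key step and the new reaction.
- The β-keto ester comes from the acetoacetate dianion and propargyl bromide.
- The dihydroxy acid comes from (S)-2-methylbutanal: a catalytic asymmetric diazoacetate aldol sets C3, diazo-to-ketone oxidation and chelation-controlled allylation set the quaternary C2, and saponification follows.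
- Ring order: the dihydropyranone is formed once, in the ring-expansion step, before the fragments are joined.

Whichever ProPhenol enantiomer gives the (3S) adduct in step 2 is the one used.

**Route**

Step 1
Reactants: 1 (S)-2-methylbutan-1-ol
Product: 2 (S)-2-methylbutanal
Conditions: TEMPO (1 mol %), KBr (10 mol %), NaOCl (1.1 equiv), NaHCO3, CH2Cl2/H2O, 0 °C; short-path distillation, used at once
Reagents that add atoms: none
Why: Anelli oxidation (TEMPO/NaOCl) stops at the aldehyde and is established to leave the α-stereocentre of this aldehyde intact.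

Step 2
Reactants: 2 (S)-2-methylbutanal; 3 ethyl diazoacetate
Product: 4 ethyl (3S,4S)-2-diazo-3-hydroxy-4-methylhexanoate
Conditions: ProPhenol (5 mol %, one enantiomer), Bu2Mg (10 mol %), cis-cyclopentane-1,2-diol (5 mol %), THF, −20 °C
Reagents that add atoms: none
Why: Catalytic asymmetric direct aldol addition of a diazoacetate (an addition without co-product), in which the catalyst sets the C3 carbinol because the methyl/ethyl-branched aldehyde has almost no facial bias of its own, while the mild conditions at −20 °C spare the α-stereocentre.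

Step 3
Reactants: 4 ethyl (3S,4S)-2-diazo-3-hydroxy-4-methylhexanoate; 5 allyl bromide
Product: 8 ethyl (2S,3S,4S)-2,3-dihydroxy-4-methyl-2-(prop-2-en-1-yl)hexanoate, via α-keto ester 6 (not isolated), via allylindium sesquibromide 7 (not isolated)
Conditions: DMDO (1.2 equiv), acetone, 0 °C, then evaporate; In powder (1.5 equiv), 5 (2 equiv), THF/H2O 1:1, 23 °C
Reagents that add atoms: dimethyldioxirane CC1(C)OO1
Why: Dimethyldioxirane oxidises the diazo group to the ketone with only N2 and acetone as co-products, and the indium-mediated Barbier allylation in water then runs under Cram-chelate control (trivalent indium bridges the free C3 hydroxyl and the ketone oxygen, allyl enters anti to the sec-butyl group), which sets the quaternary C2 as S.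

Step 4
Reactants: 8 ethyl (2S,3S,4S)-2,3-dihydroxy-4-methyl-2-(prop-2-en-1-yl)hexanoate
Product: 9 (2S,3S,4S)-2,3-dihydroxy-4-methyl-2-(prop-2-en-1-yl)hexanoic acid
Conditions: LiOH (3 equiv), THF/H2O 3:1, 23 → 40 °C; then 1 M HCl to pH 2
Reagents that add atoms: lithium hydroxide [Li+].[OH-]
Why: Saponification of a hydroxyl-activated ester, in which no stereocentre can epimerise (C2 is quaternary, C3 and C4 are not acidic) and retro-aldol cleavage is negligible at this temperature.

Step 5
Reactants: 10 methyl acetoacetate; 11 propargyl bromide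
Product: 13 methyl 3-oxohept-6-ynoate, via acetoacetate dianion 12 (not isolated)
Conditions: NaH (1.1 equiv), THF, 0 °C; n-BuLi (1.05 equiv), 0 °C; 11 (1.0 equiv), 0 → 23 °C; 1 M HCl
Reagents that add atoms: none
Why: Weiler dianion alkylation, in which the more basic γ-carbanion of the dianion is alkylated selectively by the propargylic bromide (SN2).

Step 6
Reactants: 13 methyl 3-oxohept-6-ynoate; 14 (R)-β-butyrolactone [(4R)-4-methyloxetan-2-one]
Product: 17 (6R)-4-hydroxy-6-methyl-3-(pent-4-ynoyl)-5,6-dihydro-2H-pyran-2-one, via magnesium enolate 15 (not isolated), via open-chain hydroxy tricarbonyl ester 16 (not isolated)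
Conditions: Mg(OTf)2 (1.2 equiv), iPr2NEt (2.5 equiv), MeCN, 0 → 40 °C; then 1 M HCl, THF, 23 °C
Reagents that add atoms: none
Why: Proposed new method: a C-acylative two-atom ring expansion of a β-lactone, in which soft enolisation gives the chelated magnesium enolate 15, whose carbon attacks the magnesium-activated lactone carbonyl (acyl C–O cleavage driven by about 23 kcal/mol of ring strain, so the lactone stereocentre is never touched and stays R) to give 16 as its chelated triacylmethanide, and the freed δ-hydroxyl then closes onto the neighbouring methyl ester with loss of methanol, so that the four-membered lactone becomes the six-membered 3-acyl-4-hydroxy-dihydropyranone, whose magnesium chelate is the thermodynamic sink; triflate is chosen as counter-ion because a halide would open the lactone at C4, and the closest known reaction types are the magnesium salt/amine soft-enolisation C-acylation of β-keto esters by acid chlorides and activated esters, the Claisen opening of lactones by ester enolates, and acyl-transfer ring expansions of lactones and lactams.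

Step 7
Reactants: 9 (2S,3S,4S)-2,3-dihydroxy-4-methyl-2-(prop-2-en-1-yl)hexanoic acid; 17 (6R)-4-hydroxy-6-methyl-3-(pent-4-ynoyl)-5,6-dihydro-2H-pyran-2-one
Product: 18 alternaric acid [(2S,3E)-2-hydroxy-2-[(1S,2S)-1-hydroxy-2-methylbutyl]-9-[(6R)-4-hydroxy-6-methyl-2-oxo-5,6-dihydro-2H-pyran-3-yl]-6-methylidene-9-oxonon-3-enoic acid]
Conditions: [CpRu(MeCN)3]PF6 (10 mol %), acetone, 23 °C; 9 (1.2 equiv); reversed-phase chromatography
Reagents that add atoms: none
Why: Ruthenium-catalysed alkene–alkyne coupling (a formal Alder-ene addition through a ruthenacyclopentene and β-hydride elimination, without co-product) joins the internal alkyne carbon to the terminal alkene carbon, which gives the 1,1-disubstituted alkene and the E-alkene of the skipped diene while touching no stereocentre; tolerance of the free hydroxyl and acidic groups is expected for this cationic catalyst but is not shown for this pair of partners.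

**Compound list**

1 | (S)-2-methylbutan-1-ol | CC[C@H](C)CO | starting material
2 | (S)-2-methylbutanal | CC[C@H](C)C=O | intermediate
3 | ethyl diazoacetate | CCOC(=O)C=[N+]=[N-] | starting material
4 | ethyl (3S,4S)-2-diazo-3-hydroxy-4-methylhexanoate | CCOC(=O)C(=[N+]=[N-])[C@@H](O)[C@@H](C)CC | intermediate
5 | allyl bromide | C=CCBr | starting material
6 | ethyl (3S,4S)-3-hydroxy-4-methyl-2-oxohexanoate | CCOC(=O)C(=O)[C@@H](O)[C@@H](C)CC | intermediate (not isolated)
7 | allylindium sesquibromide, (C3H5)3In2Br3 | C=CC[In](Br)CC=C.C=CC[In](Br)Br | intermediate (not isolated)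
8 | ethyl (2S,3S,4S)-2,3-dihydroxy-4-methyl-2-(prop-2-en-1-yl)hexanoate | C=CC[C@@](O)(C(=O)OCC)[C@@H](O)[C@@H](C)CC | intermediate
9 | (2S,3S,4S)-2,3-dihydroxy-4-methyl-2-(prop-2-en-1-yl)hexanoic acid | C=CC[C@@](O)(C(=O)O)[C@@H](O)[C@@H](C)CC | intermediate
10 | methyl acetoacetate | COC(=O)CC(C)=O | starting material
11 | propargyl bromide | C#CCBr | starting material
12 | methyl acetoacetate dianion (sodium lithium salt) | [Na+].[Li+].[CH2-]C(=O)[CH-]C(=O)OC | intermediate (not isolated)
13 | methyl 3-oxohept-6-ynoate | C#CCCC(=O)CC(=O)OC | intermediate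
14 | (R)-β-butyrolactone, (4R)-4-methyloxetan-2-one | C[C@@H]1CC(=O)O1 | starting material
15 | magnesium enolate of 13 (triflate as second counter-ion) | C#CCCC(=O)C=C([O-])OC.[Mg+2].[O-]S(=O)(=O)C(F)(F)F | intermediate (not isolated)
16 | methyl 2-[(3R)-3-hydroxybutanoyl]-3-oxohept-6-ynoate | C#CCCC(=O)C(C(=O)OC)C(=O)C[C@@H](C)O | intermediate (not isolated)
17 | (6R)-4-hydroxy-6-methyl-3-(pent-4-ynoyl)-5,6-dihydro-2H-pyran-2-one | C#CCCC(=O)C1=C(O)C[C@@H](C)OC1=O | intermediate
18 | alternaric acid | C=C(C/C=C/[C@@](O)(C(=O)O)[C@@H](O)[C@@H](C)CC)CCC(=O)C1=C(O)C[C@@H](C)OC1=O | target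

**Step count and risks**

Total steps: 7. Longest linear sequence: 5 steps (1 → 2 → 4 → 8 → 9 → 18).

The three steps most likely to fail:

Step 6 (the new ring expansion). The magnesium enolate may attack the lactone at C4 (alkyl C–O cleavage, C-alkylation) or on oxygen, or the lactone may oligomerise before it is acylated. The fallback uses known chemistry and sets out from 14. The lithium enolate of tert-butyl acetate (LiN(iPr)2, THF, −78 °C) opens the lactone at the acyl carbon in a Claisen condensation to give tert-butyl (5R)-5-hydroxy-3-oxohexanoate F1. TFA in CH2Cl2 cleaves the tert-butyl ester and closes the ring to (6R)-4-hydroxy-6-methyl-5,6-dihydro-2H-pyran-2-one F2. Pent-4-ynoic acid, DCC and DMAP in CH2Cl2 give the enol ester (6R)-6-methyl-2-oxo-5,6-dihydro-2H-pyran-4-yl pent-4-ynoate F3, which DMAP isomerises in the same flask by O-to-C acyl migration; the route is rejoined at 17.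

Step 7 (ruthenium coupling of two unprotected, acidic partners). The chelating acylpyranone or the α-hydroxy acid may bind the cationic ruthenium centre, and some linear regioisomer is expected. The fallback moves the coupling to partners without the tricarbonyl unit and sets out from 8. Ester 8 and pent-4-ynoic acid are coupled with [CpRu(MeCN)3]PF6 in acetone to (6E,8S,9S,10S)-8-(ethoxycarbonyl)-8,9-dihydroxy-10-methyl-4-methylidenedodec-6-enoic acid F4. DCC and DMAP join F4 to the pyranone F2 (made as in the fallback to step 6), first as the enol ester (6R)-6-methyl-2-oxo-5,6-dihydro-2H-pyran-4-yl (6E,8S,9S,10S)-8-(ethoxycarbonyl)-8,9-dihydroxy-10-methyl-4-methylidenedodec-6-enoate F5 and, after DMAP-mediated O-to-C acyl migration, as alternaric acid ethyl ester F6. LiOH in THF/H2O at 0 °C (the acylpyranone is shielded as its enolate) then gives 18, where the route is rejoined.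

Step 3 (quaternary C2 by chelation control on a labile α-keto ester). The keto ester may tautomerise before it is trapped, or the chelate control may be incomplete. The fallback builds C2 by self-regeneration of a stereocentre and sets out from 2. The cis-dioxolanone (2R,5R)-2-tert-butyl-5-(prop-2-en-1-yl)-1,3-dioxolan-4-one F7 is made from commercial (R)-2-hydroxypent-4-enoic acid and pivalaldehyde (TsOH, pentane, water removal). It is deprotonated (LiN(iPr)2, THF, −78 °C) and added to aldehyde 2, which enters trans to the tert-butyl group. This gives (2R,5S)-2-tert-butyl-5-[(1S,2S)-1-hydroxy-2-methylbutyl]-5-(prop-2-en-1-yl)-1,3-dioxolan-4-one F8 after chromatographic removal of the carbinol epimer, since selectivity at the carbinol is expected to be modest. LiOH in THF/H2O opens the acetal lactone, and the route is rejoined at 9.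

**Further compounds**

F1 | step 6 | tert-butyl (5R)-5-hydroxy-3-oxohexanoate | CC(C)(C)OC(=O)CC(=O)C[C@@H](C)O
F2 | step 6 | (6R)-4-hydroxy-6-methyl-5,6-dihydro-2H-pyran-2-one | C[C@@H]1CC(O)=CC(=O)O1
F3 | step 6 | (6R)-6-methyl-2-oxo-5,6-dihydro-2H-pyran-4-yl pent-4-ynoate | C#CCCC(=O)OC1=CC(=O)O[C@H](C)C1
F4 | step 7 | (6E,8S,9S,10S)-8-(ethoxycarbonyl)-8,9-dihydroxy-10-methyl-4-methylidenedodec-6-enoic acid | C=C(C/C=C/[C@@](O)(C(=O)OCC)[C@@H](O)[C@@H](C)CC)CCC(=O)O
F5 | step 7 | (6R)-6-methyl-2-oxo-5,6-dihydro-2H-pyran-4-yl (6E,8S,9S,10S)-8-(ethoxycarbonyl)-8,9-dihydroxy-10-methyl-4-methylidenedodec-6-enoate | C=C(C/C=C/[C@@](O)(C(=O)OCC)[C@@H](O)[C@@H](C)CC)CCC(=O)OC1=CC(=O)O[C@H](C)C1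
F6 | step 7 | alternaric acid ethyl ester | C=C(C/C=C/[C@@](O)(C(=O)OCC)[C@@H](O)[C@@H](C)CC)CCC(=O)C1=C(O)C[C@@H](C)OC1=O
F7 | step 3 | (2R,5R)-2-tert-butyl-5-(prop-2-en-1-yl)-1,3-dioxolan-4-one | C=CC[C@H]1O[C@@H](C(C)(C)C)OC1=O
F8 | step 3 | (2R,5S)-2-tert-butyl-5-[(1S,2S)-1-hydroxy-2-methylbutyl]-5-(prop-2-en-1-yl)-1,3-dioxolan-4-one | C=CC[C@@]1([C@@H](O)[C@@H](C)CC)O[C@@H](C(C)(C)C)OC1=O
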